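All runs stem from a simulated flask for substances that don't exist; the scatter is artificial.

- Leave the bath alone if you take over these flasks for the share of target in target plus side product: I could read no shift with temperature in the earlier runs.

| setting | teal | amber | blue | north-east | north-west | south | north |
|---|---|---|---|---|---|---|---|
| solid substrate | 0.40 M | 0.40 M | 0.40 M | 0.40 M | 0.40 M | 0.40 M | 0.40 M |
| partner | 1.2 equiv | 1.2 equiv | 2.4 equiv | 1.20 equiv | 1.20 equiv | 1.20 equiv | 1.20 equiv |
| protic impurity | 0.56 M | 0.88 M | 0.40 M | 0.400 M | 0.400 M | 0.400 M | 0.400 M |
| temperature | 95 °C | 128 °C | 95 °C | 100 °C | 80 °C | 120 °C | 140 °C |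
| remark | run made earlier | run made earlier | run made earlier |  |  |  |  |
| time |  |  |  | 2.5 h | 2.5 h | 2.5 h | 2.5 h |

- teal (time / h: target / %, side product / %, solid substrate / %): 0.200: 2, 0, 94; 0.333: 2, 2, 93; 0.500: 11, 3, 91; 0.667: 9, 2, 85; 1.00: 17, 4, 79; 1.50: 27, 6, 68; 2.50: 42, 10, 48
- amber (time / min: target / %, side product / %, solid substrate / %): 2.00: 1, 0, 103; 6.00: 2, 1, 97; 10.0: 2, 3, 95; 15.0: 4, 0, 94; 25.0: 9, 3, 88; 30.0: 10, 3, 86; 40.0: 13, 4, 82
- blue (time / h: target / %, side product / %, solid substrate / %): 0.200: 2, 0, 96; 0.667: 8, 1, 85; 1.33: 25, 3, 72; 2.00: 36, 8, 57; 2.50: 44, 6, 44

(standard deviation of a reading: 1.5 percentage points)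

- solid, in amounts per volume of the solution: solid substrate
- the earlier runs were read with a standard deviation of 1.5 percentage points
- on the list of suspects stand: starting material -> side product; starting material <-> intermediate; starting material -> target; partner + protic impurity -> quenched reagent; solid substrate <-> starting material
- at the start none of the solid substrate is in solution
- what has only dissolved of solid substrate counts as not reacted

- the flask that comes out highest in share of target in all that became target or side product, or "all alike" when all lie within 1.5 percentage points (north-east / north-west / south / north / all alike)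
- share of target in all that became target or side product, north-east
- share of target in all that became target or side product, north-west
- share of target in all that became target or side product, south
- share of target in all that became target or side product, north

- The list of suspects has solid substrate dissolving to starting material, with target and side product each leaving starting material by one step. So I pooled the last readings of the earlier runs: target over target plus side product came to 83.2%, and I carried this as the split, my word for the selectivity.
- Run by run, that share read 80.8% in teal and 88.0% in blue, both at 95 °C, and 76.5% in amber at 128 °C.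
- Teal and blue, at one temperature but with different charges of partner and protic impurity, lay 7.2 percentage points apart, which was more than the 4.3 points from teal to amber. Amber's side product reading of 4% carried a scatter of 1.5 points, so I took the temperature trend as unread.
- When you come at 2.5 h, expect target and side product in the split, with solid substrate, dissolved or not, still there, as in the 48% read in teal at 2.50 h. I wrote 83.2% against north-east, north-west, south and north, and so answered all alike.
- The forecast differed from mine: it gave 87% for north-west, 82% for north-east, 77% for south and 71% for north, named north-west, and said “The coolest flask is best.”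
- The flasks gave 83.0% in north-east, 83.0% in north-west, 83.0% in south and 83.0% in north, so the answer was all alike.

    starting material → side product (k = 6.42 × 10⁻⁵ s⁻¹, Ea = 121 kJ mol⁻¹)
    starting material ⇌ intermediate (K = 0.210, k = 8.78 × 10⁻⁵ s⁻¹, Ea = 113 kJ mol⁻¹, ΔH = −29.0 kJ mol⁻¹)
    starting material → target (k = 3.14 × 10⁻⁴ s⁻¹, Ea = 121 kJ mol⁻¹)
    partner + protic impurity → quenched reagent (k = 0.00436 M⁻¹ s⁻¹, Ea = 79.0 kJ mol⁻¹)
    solid substrate ⇌ starting material, rate k5*(cs5 - [starting material]) while solid is left; crystals form when [starting material] > cs5 (solubility = 0.0610 M, k = 4.88 × 10⁻⁴ s⁻¹)
    (constants at 80 °C)

- In north-west at 2.50 h, starting material went to target 4.9 times as fast as to side product, and that flask's share stood at 83.0%. In a repeat of north-west at 65 °C, which held 4.83% target, the split gives 0.975% side product, and that flask held 0.988%, a share of 83.0%.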